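## The problem

The target joins C3 of apigenin (rings A, B, C) to C6'' of (2S)-4',5,7-trihydroxyflavan (rings A'', B'', C''). The C3–C6'' bond is the hard part. C3 lies between the C2 aryl group and the C4 carbonyl, and C6'' lies between the oxygenated C5'' and C7'', so a direct coupling would have to make a tetra-ortho-substituted biaryl-type bond. C6'' and C8'' of a 5,7-dioxygenated flavan are also nearly alike, and electrophiles usually prefer C8'', so the 3,6'' linkage must be fixed by construction. The only stereocentre is C2'' (S). Nothing else in the molecule can control it, so it must be set by a reagent, and once set it cannot be corrected. C2'' is a para-oxygenated benzylic ether carbon: acid that ionises C2''–O1'' racemises it, and hydrogenolysis can cleave the same bond. The five phenols need protecting groups that leave without acid. The chromone is open to hard nucleophiles at C2. The feature that makes the key step possible is ring A'': a pentasubstituted benzene with oxygen at C5'', C7'' and C8a'' in a 1,3,5 relation and C6'' between two of them. This is the pattern formed when a 3-alkoxy vinylketene (carbonyl becomes C7''–OH, alkoxy becomes O1'') is annulated with an oxygenated alkyne (its oxygen becomes O5'') whose other carbon carries the flavone.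

## Retrosynthesis

**Protecting groups.** Target 26 is traced back to tetrabenzyl ether 25 and then to silyl ether 24. Benzyl ethers on the four outer phenols leave together under neutral hydrogenolysis. The triisopropylsilyl group on O5'' is not chosen freely: it is what the alkyne partner delivers, and fluoride removes it. No acid is needed after the stereocentre is in place.

**Ring A'' (key disconnection).** In 24 the bonds C6''–C7'', C4a''–C5'' and C7''–C8'' are cut. This gives cyclobutenone 10 (C7'', C8'', C8a'', C4a'', with the pyran and C2'' in place) and siloxyalkyne 19 (C5'', C6'', with the flavone on C6''). The neighbouring cut, C3–C6'', would need a hindered cross-coupling and a C6''-selective handle on a flavan. Here the C3–carbon bond is made earlier as an unhindered sp2–sp bond, and ring A'' is grown around it. C6'' cannot be confused with C8'', because the preformed pyran fixes O1'' and the polarity of ketene and ynol ether fixes the rest. Both precursors are far simpler than 24: one has a single ring fusion and the stereocentre, the other is a flavone with a two-carbon side chain. The forward reaction must open a donor-stabilised cyclobutenone thermally and must accept a bulky, electron-poor group on the nucleophilic alkyne carbon.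

**Siloxyalkyne 19.** The O–C(sp) bond is cut back to terminal alkyne 16 (acetylide oxidation, then O-silylation). The C3–C(sp) bond is cut back through silylalkyne 15 to iodide 14 (Sonogashira coupling). The C3–I bond is cut back to tribenzyl ether 12 (C3 lithiation) and then to apigenin 11. Each cut removes one small unit and uses a reaction known on flavones or aryl alkynes.

**Cyclobutenone 10.** The obvious route is dichloroketene addition to a 2-aryl-3,4-dihydro-2H-pyran, and it gives the right connectivity. It was rejected because it ends in a saturated β-alkoxycyclobutanone. Dehydrogenating that to the enone has little precedent, and any enolate would expel the ring oxygen. The oxidation level is therefore brought in with an alkyne. The O1''–C8a'' bond of 10 is cut to hydroxy cyclobutenone 9, which closes by vinylogous transesterification without touching the C2''–O bond. The two C–C bonds of the four-membered ring in silyl ether 8 are cut to ynol ether 7 and ketene. Because a 2-substituted cyclobutane-1,3-dione core is symmetric, the ring closure has no regiochemical question.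

**Ynol ether 7.** The C(sp)–C(sp3) bond is cut to ethoxyacetylene and the primary triflate 6 of alcohol 5. A primary triflate is asked for because lithium alkoxyacetylides are alkylated only by very reactive electrophiles.

**Stereocentre.** Alcohol 5 goes back through silyl ether 4 to hydroxy ester 3. Its C–O stereocentre is cut to keto ester 2 (catalytic asymmetric transfer hydrogenation), and 2 to commercial ketone 1 (Claisen condensation). An aryl ketone flanked by an ester is a very reliable substrate for this reduction, and the C–O bond formed here is never broken again.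

## Roads not taken

**Alternative 1:** ring C'' would be closed last by ring-closing metathesis of aryl 1-arylallyl ether A1, which carries an ortho vinyl group. The second-generation Grubbs catalyst RuCl2(=CHPh)(PCy3)(H2IMes) would form C3''=C4'' and give 2H-chromene A2. Every reaction involved is well known, which the chosen plan cannot claim for its key step. One hydrogenation would then saturate the chromene and remove all six benzyl groups, so the endgame is one step shorter. Against this, A1 already contains the C3–C6'' bond, which must first be made by a tetra-ortho-substituted coupling. Ring A'' of A1 needs three differentiated oxygens and a vinyl group placed correctly. The acyclic, doubly activated ether in A1 is far more prone to ionisation and to hydrogenolysis than the cyclic ether of the flavan. The chosen plan offers an unhindered bond construction and a stereocentre set early on a simple ketone.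

**Alternative 2:** ring C of the flavone would be built by oxidative annulation of 2-hydroxybenzaldehyde A3 with diaryl alkyne A4, using [Cp*RhCl2]2 and Cu(OAc)2. This forms C3–C4 and O1–C2 and gives hexabenzyl ether A5. It is the most convergent option, avoids any hindered biaryl coupling, and needs only one deprotection step. Its weak points are two. A4 requires a C6''-selective functionalisation of a 5,7-dioxygenated flavan, where C8'' is normally favoured. The two aryl groups on the alkyne of A4 are both electron-rich, so nothing directs which one ends at C2 and which at C3. The chosen plan is less convergent at the flavone but settles both regiochemical questions by the way the atoms are assembled.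

**Alternative 3:** ring C'' would be closed on a symmetric arene. The phenoxide of bromide A6 would attack the tethered primary carbon through its ortho ring carbon, form C4''–C4a'' and give A7, which is identical with 25. Symmetry removes the C6''/C8'' problem, and the reaction types are all known. The costs are a tetra-ortho-substituted coupling to make the 3-(2,4,6-trioxygenated phenyl)flavone, a selective alkylation of the para oxygen, and a stereospecific substitution at a para-alkoxybenzylic carbon, which can leak through the cation. Competition between O- and C-alkylation is a further risk. It is the best of the three and serves below as the fallback for the key step. The chosen plan is shorter and never breaks the C–O bond of the stereocentre.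

Key step: step 13

Assumption: ethoxyacetylene (hexane solution) and ketene gas from a laboratory generator (cracking of diketene) are taken as available; double-primed locants denote the flavan unit.

## Route

Step 1
Reactants: 1 4'-(benzyloxy)acetophenone
Product: 2 ethyl 3-[4-(benzyloxy)phenyl]-3-oxopropanoate
Conditions: NaH, (EtO)2CO, THF, reflux; then aq. HCl
Reagents that add atoms: diethyl carbonate, CCOC(=O)OCC
Why: Crossed Claisen condensation of the ketone enolate with the carbonate; deprotonation of the β-keto ester by NaH drives it to completion and the benzyl ether is inert.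

Step 2
Reactants: 2 ethyl 3-[4-(benzyloxy)phenyl]-3-oxopropanoate
Product: 3 ethyl (3S)-3-[4-(benzyloxy)phenyl]-3-hydroxypropanoate
Conditions: RuCl[(S,S)-TsDPEN](p-cymene) (1 mol %), HCO2H/Et3N 5:2, DMF, 30 °C
Reagents that add atoms: none
Why: Noyori–Ikariya asymmetric transfer hydrogenation of an aryl ketone; the (S,S)-ligand should deliver hydride to the face that gives the (S)-carbinol, as it does for acetophenone-type ketones, and ester and benzyl ether are not reduced.

Step 3
Reactants: 3 ethyl (3S)-3-[4-(benzyloxy)phenyl]-3-hydroxypropanoate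
Product: 4 ethyl (3S)-3-[4-(benzyloxy)phenyl]-3-[(tert-butyldimethylsilyl)oxy]propanoate
Conditions: t-BuMe2SiCl, imidazole, DMF, rt
Reagents that add atoms: tert-butyldimethylsilyl chloride, CC(C)(C)[Si](C)(C)Cl
Why: Standard silylation of a secondary alcohol; the mild base does not trigger β-elimination of the β-oxy ester.

Step 4
Reactants: 4 ethyl (3S)-3-[4-(benzyloxy)phenyl]-3-[(tert-butyldimethylsilyl)oxy]propanoate
Product: 5 (3S)-3-[4-(benzyloxy)phenyl]-3-[(tert-butyldimethylsilyl)oxy]propan-1-ol
Conditions: i-Bu2AlH, CH2Cl2, −78 → 0 °C; Rochelle salt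
Reagents that add atoms: none
Why: Hydride reduction of the ester to the primary alcohol; silyl and benzyl ethers survive and the stereocentre is not enolisable.

Step 5
Reactants: 5 (3S)-3-[4-(benzyloxy)phenyl]-3-[(tert-butyldimethylsilyl)oxy]propan-1-ol
Product: 7 tert-butyl({(1S)-1-[4-(benzyloxy)phenyl]-5-ethoxypent-4-yn-1-yl}oxy)dimethylsilane, via triflate 6 (not isolated)
Conditions: Tf2O, 2,6-lutidine, CH2Cl2, −78 °C; then LiC≡COEt (HC≡COEt, n-BuLi), THF, −78 → −20 °C
Reagents that add atoms: ethoxyacetylene, C#COCC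
Why: SN2 alkylation of lithium ethoxyacetylide by a primary triflate, which reacts at the low temperature where the acetylide is stable; the stereocentre is three atoms away.

Step 6
Reactants: 7 tert-butyl({(1S)-1-[4-(benzyloxy)phenyl]-5-ethoxypent-4-yn-1-yl}oxy)dimethylsilane
Product: 8 2-{(3S)-3-[4-(benzyloxy)phenyl]-3-[(tert-butyldimethylsilyl)oxy]propyl}-3-ethoxycyclobut-2-en-1-one
Conditions: CH2=C=O (gas, excess), CH2Cl2, 0 °C → rt
Reagents that add atoms: ketene, C=C=O
Why: [2+2] cycloaddition of ketene with an ynol ether; the alkyl-bearing alkyne carbon attacks the ketene carbonyl carbon, which places the ethoxy group at C3 and the chain at C2 of the cyclobutenone.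

Step 7
Reactants: 8 2-{(3S)-3-[4-(benzyloxy)phenyl]-3-[(tert-butyldimethylsilyl)oxy]propyl}-3-ethoxycyclobut-2-en-1-one
Product: 10 (3S)-3-[4-(benzyloxy)phenyl]-2-oxabicyclo[4.2.0]oct-1(6)-en-7-one, via hydroxy cyclobutenone 9 (not isolated)
Conditions: HF·pyridine, THF, 0 °C → rt; then PPTS (cat.), toluene, 5 Å sieves, 50 °C
Reagents that add atoms: none
Why: Fluoride desilylation, then acid-catalysed vinylogous transesterification (addition of the alcohol to C3 and loss of ethanol) closes the six-membered ring. The C–O bond of the stereocentre is not broken, so the configuration is retained, and the symmetric 1,3-dioxygenated four-membered core allows only one product.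

Step 8
Reactants: 11 apigenin
Product: 12 5,7-bis(benzyloxy)-2-[4-(benzyloxy)phenyl]-4H-chromen-4-one
Conditions: BnBr, K2CO3, Bu4NI (cat.), DMF, 80 °C
Reagents that add atoms: benzyl bromide, BrCc1ccccc1
Why: Williamson etherification; heat and excess halide are needed for the hydrogen-bonded 5-hydroxyl.

Step 9
Reactants: 12 5,7-bis(benzyloxy)-2-[4-(benzyloxy)phenyl]-4H-chromen-4-one
Product: 14 5,7-bis(benzyloxy)-2-[4-(benzyloxy)phenyl]-3-iodo-4H-chromen-4-one, via 3-lithioflavone 13 (not isolated)
Conditions: LiN(i-Pr)2, THF, −78 °C; I2, −78 → 0 °C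
Reagents that add atoms: iodine, II
Why: Deprotonation of the flavone at C3, the vinylic position acidified by the adjacent carbonyl and ring oxygen, followed by iodinolysis; a known way to 3-iodoflavones.

Step 10
Reactants: 14 5,7-bis(benzyloxy)-2-[4-(benzyloxy)phenyl]-3-iodo-4H-chromen-4-one
Product: 15 5,7-bis(benzyloxy)-2-[4-(benzyloxy)phenyl]-3-[(trimethylsilyl)ethynyl]-4H-chromen-4-one
Conditions: HC≡CSiMe3, PdCl2(PPh3)2 (5 mol %), CuI (10 mol %), Et3N, DMF, 50 °C
Reagents that add atoms: ethynyltrimethylsilane, C#C[Si](C)(C)C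
Why: Sonogashira coupling; the iodide on the electron-poor enone carbon adds readily to palladium, and the linear alkyne is not affected by the two flanking groups.

Step 11
Reactants: 15 5,7-bis(benzyloxy)-2-[4-(benzyloxy)phenyl]-3-[(trimethylsilyl)ethynyl]-4H-chromen-4-one
Product: 16 5,7-bis(benzyloxy)-2-[4-(benzyloxy)phenyl]-3-ethynyl-4H-chromen-4-one
Conditions: K2CO3 (0.2 equiv), MeOH/THF, 0 °C
Reagents that add atoms: none
Why: Methoxide-catalysed protodesilylation of the alkynylsilane; low temperature and substoichiometric base limit conjugate attack on the chromone.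

Step 12
Reactants: 16 5,7-bis(benzyloxy)-2-[4-(benzyloxy)phenyl]-3-ethynyl-4H-chromen-4-one
Product: 19 5,7-bis(benzyloxy)-2-[4-(benzyloxy)phenyl]-3-{[(triisopropylsilyl)oxy]ethynyl}-4H-chromen-4-one, via lithium acetylide 17 (not isolated), via lithium ynolate 18 (not isolated)
Conditions: LiN(SiMe3)2, THF, −78 °C; t-BuOOLi (t-BuOOH, LiN(SiMe3)2), −78 → 0 °C; i-Pr3SiOTf, −78 °C
Reagents that add atoms: tert-butyl hydroperoxide, CC(C)(C)OO; triisopropylsilyl trifluoromethanesulfonate, CC(C)[Si](C(C)C)(C(C)C)OS(=O)(=O)C(F)(F)F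
Why: Oxidation of a lithium acetylide by lithium tert-butyl peroxide to the ynolate (Julia oxidation), then O-silylation with the bulky silyl triflate (Kozmin protocol); the sequence is known for aryl and alkyl terminal alkynes.

Step 13
Reactants: 10 (3S)-3-[4-(benzyloxy)phenyl]-2-oxabicyclo[4.2.0]oct-1(6)-en-7-one; 19 5,7-bis(benzyloxy)-2-[4-(benzyloxy)phenyl]-3-{[(triisopropylsilyl)oxy]ethynyl}-4H-chromen-4-one
Product: 24 5,7-bis(benzyloxy)-2-[4-(benzyloxy)phenyl]-3-{(2S)-2-[4-(benzyloxy)phenyl]-7-hydroxy-5-[(triisopropylsilyl)oxy]-3,4-dihydro-2H-chromen-6-yl}-4H-chromen-4-one, via vinylketene 20 (not isolated), via spirocyclobutenone 21 (not isolated), via dienylketene 22 (not isolated), via cyclohexadienone 23 (not isolated)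
Conditions: 10 (1.3 equiv), toluene (0.3 M), sealed tube, argon, 80 → 110 °C
Reagents that add atoms: none
Why: Proposed new method: the closest known reaction is the Danheiser benzannulation of alkyl- or aryl-substituted cyclobutenones with siloxyalkynes to resorcinol monosilyl ethers; it has not been shown with a ring-fused 3-alkoxycyclobutenone or with a siloxyalkyne bearing a hindered, electron-poor heteroaryl group. Heat should open 10 by four-electron electrocyclic ring opening to vinylketene 20. The flavone-bearing carbon of 19, the nucleophilic end of the silyl ynol ether, then adds to the ketene carbonyl carbon (C6''–C7'') and the ketene α-carbon closes onto the oxygenated alkyne carbon (C4a''–C5''), a stepwise [2+2] cycloaddition giving spirocyclobutenone 21. Reversible four-electron opening of 21 gives dienylketene 22; the isomer with the ketene cis to the methylidene closes ring A'' by six-electron electrocyclisation (C7''–C8'') to cyclohexadienone 23, and enolisation to the C7'' phenol makes the sequence irreversible. No stereocentre is formed; C2'' lies outside the reacting π system, and the neutral aprotic medium cannot ionise its benzylic C–O bond. The one selectivity needed is the mutual orientation of ketene and alkyne, which the polarity of both partners fixes, so the flavone ends between O5'' and O7'' and the preformed pyran keeps O1'' on C8a''. The alkoxy group makes the terminal methylidene of the vinylketene more nucleophilic, which should help the last closure, while the vinylogous-ester stabilisation of 10 is the reason for the higher final temperature.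

Step 14
Reactants: 24 (the 5''-O-triisopropylsilyl ether from step 13)
Product: 25 5,7-bis(benzyloxy)-2-[4-(benzyloxy)phenyl]-3-{(2S)-2-[4-(benzyloxy)phenyl]-5,7-dihydroxy-3,4-dihydro-2H-chromen-6-yl}-4H-chromen-4-one
Conditions: Bu4NF, AcOH, THF, 0 °C
Reagents that add atoms: none
Why: Fluoride cleavage of an aryl silyl ether; acetic acid buffers the phenoxide so the electron-rich ring is not exposed to base and air.

Step 15
Reactants: 25 (the 5'',7''-diol tetrabenzyl ether from step 14)
Product: 26 5,7-dihydroxy-3-[(2S)-5,7-dihydroxy-2-(4-hydroxyphenyl)-3,4-dihydro-2H-chromen-6-yl]-2-(4-hydroxyphenyl)-4H-chromen-4-one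
Conditions: H2 (1 atm), Pd/C (10 %), EtOAc/MeOH, rt
Reagents that add atoms: none
Why: Hydrogenolysis of the four aryl benzyl ethers; the tetrasubstituted C2=C3 bond of the flavone and the cyclic benzylic ether of the flavan should survive at ambient pressure and short reaction time.

## Compound list

1 | 4'-(benzyloxy)acetophenone | CC(=O)c1ccc(OCc2ccccc2)cc1 | starting material
2 | ethyl 3-[4-(benzyloxy)phenyl]-3-oxopropanoate | CCOC(=O)CC(=O)c1ccc(OCc2ccccc2)cc1 | intermediate
3 | ethyl (3S)-3-[4-(benzyloxy)phenyl]-3-hydroxypropanoate | CCOC(=O)C[C@H](O)c1ccc(OCc2ccccc2)cc1 | intermediate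
4 | ethyl (3S)-3-[4-(benzyloxy)phenyl]-3-[(tert-butyldimethylsilyl)oxy]propanoate | CCOC(=O)C[C@H](O[Si](C)(C)C(C)(C)C)c1ccc(OCc2ccccc2)cc1 | intermediate
5 | (3S)-3-[4-(benzyloxy)phenyl]-3-[(tert-butyldimethylsilyl)oxy]propan-1-ol | OCC[C@H](O[Si](C)(C)C(C)(C)C)c1ccc(OCc2ccccc2)cc1 | intermediate
6 | (3S)-3-[4-(benzyloxy)phenyl]-3-[(tert-butyldimethylsilyl)oxy]propyl trifluoromethanesulfonate | FC(F)(F)S(=O)(=O)OCC[C@H](O[Si](C)(C)C(C)(C)C)c1ccc(OCc2ccccc2)cc1 | intermediate (not isolated)
7 | tert-butyl({(1S)-1-[4-(benzyloxy)phenyl]-5-ethoxypent-4-yn-1-yl}oxy)dimethylsilane | CCOC#CCC[C@H](O[Si](C)(C)C(C)(C)C)c1ccc(OCc2ccccc2)cc1 | intermediate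
8 | 2-{(3S)-3-[4-(benzyloxy)phenyl]-3-[(tert-butyldimethylsilyl)oxy]propyl}-3-ethoxycyclobut-2-en-1-one | CCOC1=C(CC[C@H](O[Si](C)(C)C(C)(C)C)c2ccc(OCc3ccccc3)cc2)C(=O)C1 | intermediate
9 | 2-{(3S)-3-[4-(benzyloxy)phenyl]-3-hydroxypropyl}-3-ethoxycyclobut-2-en-1-one | CCOC1=C(CC[C@H](O)c2ccc(OCc3ccccc3)cc2)C(=O)C1 | intermediate (not isolated)
10 | (3S)-3-[4-(benzyloxy)phenyl]-2-oxabicyclo[4.2.0]oct-1(6)-en-7-one | O=C1CC2=C1CC[C@@H](c1ccc(OCc3ccccc3)cc1)O2 | intermediate
11 | apigenin | O=c1cc(-c2ccc(O)cc2)oc2cc(O)cc(O)c12 | starting material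
12 | 5,7-bis(benzyloxy)-2-[4-(benzyloxy)phenyl]-4H-chromen-4-one | O=c1cc(-c2ccc(OCc3ccccc3)cc2)oc2cc(OCc3ccccc3)cc(OCc3ccccc3)c12 | intermediate
13 | 5,7-bis(benzyloxy)-2-[4-(benzyloxy)phenyl]-3-lithio-4H-chromen-4-one | [Li]c1c(-c2ccc(OCc3ccccc3)cc2)oc2cc(OCc3ccccc3)cc(OCc3ccccc3)c2c1=O | intermediate (not isolated)
14 | 5,7-bis(benzyloxy)-2-[4-(benzyloxy)phenyl]-3-iodo-4H-chromen-4-one | O=c1c(I)c(-c2ccc(OCc3ccccc3)cc2)oc2cc(OCc3ccccc3)cc(OCc3ccccc3)c12 | intermediate
15 | 5,7-bis(benzyloxy)-2-[4-(benzyloxy)phenyl]-3-[(trimethylsilyl)ethynyl]-4H-chromen-4-one | C[Si](C)(C)C#Cc1c(-c2ccc(OCc3ccccc3)cc2)oc2cc(OCc3ccccc3)cc(OCc3ccccc3)c2c1=O | intermediate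
16 | 5,7-bis(benzyloxy)-2-[4-(benzyloxy)phenyl]-3-ethynyl-4H-chromen-4-one | C#Cc1c(-c2ccc(OCc3ccccc3)cc2)oc2cc(OCc3ccccc3)cc(OCc3ccccc3)c2c1=O | intermediate
17 | lithium acetylide of 16 (3-(lithioethynyl)flavone tribenzyl ether) | [Li]C#Cc1c(-c2ccc(OCc3ccccc3)cc2)oc2cc(OCc3ccccc3)cc(OCc3ccccc3)c2c1=O | intermediate (not isolated)
18 | lithium ynolate, 3-[(lithiooxy)ethynyl]flavone tribenzyl ether | [Li]OC#Cc1c(-c2ccc(OCc3ccccc3)cc2)oc2cc(OCc3ccccc3)cc(OCc3ccccc3)c2c1=O | intermediate (not isolated)
19 | 5,7-bis(benzyloxy)-2-[4-(benzyloxy)phenyl]-3-{[(triisopropylsilyl)oxy]ethynyl}-4H-chromen-4-one | CC(C)[Si](C(C)C)(C(C)C)OC#Cc1c(-c2ccc(OCc3ccccc3)cc2)oc2cc(OCc3ccccc3)cc(OCc3ccccc3)c2c1=O | intermediate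
20 | [(6S)-6-[4-(benzyloxy)phenyl]-2-methylideneoxan-3-ylidene]methanone (vinylketene) | O=C=C1CC[C@@H](c2ccc(OCc3ccccc3)cc2)OC1=C | intermediate (not isolated)
21 | (7S)-7-[4-(benzyloxy)phenyl]-2-{5,7-bis(benzyloxy)-2-[4-(benzyloxy)phenyl]-4-oxo-4H-chromen-3-yl}-5-methylidene-3-[(triisopropylsilyl)oxy]-6-oxaspiro[3.5]non-2-en-1-one (spiro centre of either configuration) | O=C1C(c3c(-c4ccc(OCc5ccccc5)cc4)oc4cc(OCc5ccccc5)cc(OCc5ccccc5)c4c3=O)=C(O[Si](C(C)C)(C(C)C)C(C)C)C12CC[C@@H](c3ccc(OCc4ccccc4)cc3)OC2=C | intermediate (not isolated)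
22 | 2-{5,7-bis(benzyloxy)-2-[4-(benzyloxy)phenyl]-4-oxo-4H-chromen-3-yl}-3-[(6S)-6-[4-(benzyloxy)phenyl]-2-methylideneoxan-3-ylidene]-3-[(triisopropylsilyl)oxy]prop-1-en-1-one (dienylketene) | O=C=C(c1c(-c2ccc(OCc3ccccc3)cc2)oc2cc(OCc3ccccc3)cc(OCc3ccccc3)c2c1=O)C(O[Si](C(C)C)(C(C)C)C(C)C)=C1CC[C@@H](c2ccc(OCc3ccccc3)cc2)OC1=C | intermediate (not isolated)
23 | (2S)-2-[4-(benzyloxy)phenyl]-6-{5,7-bis(benzyloxy)-2-[4-(benzyloxy)phenyl]-4-oxo-4H-chromen-3-yl}-5-[(triisopropylsilyl)oxy]-3,4-dihydro-2H-chromen-7(8H)-one | O=C1CC2=C(CC[C@@H](c3ccc(OCc4ccccc4)cc3)O2)C(O[Si](C(C)C)(C(C)C)C(C)C)=C1c1c(-c2ccc(OCc3ccccc3)cc2)oc2cc(OCc3ccccc3)cc(OCc3ccccc3)c2c1=O | intermediate (not isolated)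
24 | 5,7-bis(benzyloxy)-2-[4-(benzyloxy)phenyl]-3-{(2S)-2-[4-(benzyloxy)phenyl]-7-hydroxy-5-[(triisopropylsilyl)oxy]-3,4-dihydro-2H-chromen-6-yl}-4H-chromen-4-one | O=c1c(-c2c(O)cc3c(c2O[Si](C(C)C)(C(C)C)C(C)C)CC[C@@H](c2ccc(OCc4ccccc4)cc2)O3)c(-c2ccc(OCc3ccccc3)cc2)oc2cc(OCc3ccccc3)cc(OCc3ccccc3)c12 | intermediate
25 | 5,7-bis(benzyloxy)-2-[4-(benzyloxy)phenyl]-3-{(2S)-2-[4-(benzyloxy)phenyl]-5,7-dihydroxy-3,4-dihydro-2H-chromen-6-yl}-4H-chromen-4-one | O=c1c(-c2c(O)cc3c(c2O)CC[C@@H](c2ccc(OCc4ccccc4)cc2)O3)c(-c2ccc(OCc3ccccc3)cc2)oc2cc(OCc3ccccc3)cc(OCc3ccccc3)c12 | intermediate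
26 | 5,7-dihydroxy-3-[(2S)-5,7-dihydroxy-2-(4-hydroxyphenyl)-3,4-dihydro-2H-chromen-6-yl]-2-(4-hydroxyphenyl)-4H-chromen-4-one | O=c1c(-c2c(O)cc3c(c2O)CC[C@@H](c2ccc(O)cc2)O3)c(-c2ccc(O)cc2)oc2cc(O)cc(O)c12 | target

## Step count and risks

Total: 15 steps. Longest linear sequence: 10 steps (1 to 26 through steps 1–7 and 13–15). The flavone branch has 5 steps before the key step.

**Step 13 (key step, new method).** Three things are most likely to go wrong:
- The vinylogous-ester cyclobutenone 10 may open too slowly, so that the siloxyalkyne decomposes first.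
- Addition of the hindered, electron-poor alkyne carbon to the ketene may be slow.
- The vinylketene may acylate the product phenol.

Fallback, known reactions throughout, from 14 back to 25; it follows the symmetric-arene logic of Alternative 3. Lithiation of 1,3,5-tris(methoxymethoxy)benzene F1 (n-BuLi, THF, 0 °C) and borylation with B(OMe)3 would give [2,4,6-tris(methoxymethoxy)phenyl]boronic acid F2. Suzuki–Miyaura coupling of F2 with 14 (Pd(OAc)2, SPhos, K3PO4, toluene/water, 90 °C) would give the symmetric 3-[2,4,6-tris(methoxymethoxy)phenyl]flavone F3. This coupling is hindered, but its type is established. HCl in MeOH/THF would then free the 3-(2,4,6-trihydroxyphenyl)flavone F4. Separately, 1-[4-(benzyloxy)phenyl]-3-chloropropan-1-one F5 would be made from 4-(benzyloxy)phenylmagnesium bromide and 3-chloro-N-methoxy-N-methylpropanamide. Reduction with BH3·SMe2 and (S)-2-methyl-CBS-oxazaborolidine would give (1R)-1-[4-(benzyloxy)phenyl]-3-chloropropan-1-ol F6. Mitsunobu etherification (PPh3, DIAD, THF, 0 °C) of the least hindered, para hydroxyl of F4 with F6 would set C2'' with inversion and give the (S)-configured 3-chloropropyl aryl ether F7. Cs2CO3 and NaI in DMF would close ring C'' by C-alkylation of the phenoxide, since O-alkylation would need an eight-membered ring. This delivers 25.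

**Step 12.** The peroxide may add to C2 of the chromone, or the stabilised acetylide may be oxidised incompletely. Silylation on carbon instead of oxygen is also possible.

Fallback from 14 to 26, without the ynolate. Stille coupling of 14 with tributyl(ethoxyethynyl)stannane (PdCl2(PPh3)2, Et4NCl, DMF, 60 °C) would give 3-(ethoxyethynyl)flavone tribenzyl ether F8. Annulation of F8 with 10 under the conditions of step 13 would give the 5''-O-ethyl analogue of 24, F9; alkoxyalkynes are established partners in this reaction. BBr3 (CH2Cl2, −78 → 0 °C) would then cleave the ethyl and the four benzyl ethers to 26. The Lewis acid may open the flavan ring, which is why this is not the first choice.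

**Step 6.** Ketene may dimerise faster than it adds, or adventitious acid may hydrate the ynol ether.

Fallback from 7 to 8. The more electrophilic dichloroketene (Cl3CCOCl, Zn(Cu), Et2O/DME, rt) would give 4,4-dichloro-2-{(3S)-3-[4-(benzyloxy)phenyl]-3-[(tert-butyldimethylsilyl)oxy]propyl}-3-ethoxycyclobut-2-en-1-one F10. Reductive dechlorination (Zn, AcOH, TMEDA, EtOH, 0 °C) would then return to 8.

**Step 15.** Over-reduction is the risk: hydrogenolytic opening of the benzylic C2''–O1'' bond, or saturation of C2=C3.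

Fallback from 25 to 26. The reductive cleavage is replaced by Lewis-acid cleavage with a cation scavenger (BCl3, pentamethylbenzene, CH2Cl2, −78 °C), which touches neither the alkene nor, at this temperature, the cyclic ether. No new compound is made.

## Further compounds

F1 | step 13 | 1,3,5-tris(methoxymethoxy)benzene | COCOc1cc(OCOC)cc(OCOC)c1
F2 | step 13 | [2,4,6-tris(methoxymethoxy)phenyl]boronic acid | COCOc1cc(OCOC)c(B(O)O)c(OCOC)c1
F3 | step 13 | 5,7-bis(benzyloxy)-2-[4-(benzyloxy)phenyl]-3-[2,4,6-tris(methoxymethoxy)phenyl]-4H-chromen-4-one | O=c1c(-c2c(OCOC)cc(OCOC)cc2OCOC)c(-c2ccc(OCc3ccccc3)cc2)oc2cc(OCc3ccccc3)cc(OCc3ccccc3)c12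
F4 | step 13 | 5,7-bis(benzyloxy)-2-[4-(benzyloxy)phenyl]-3-(2,4,6-trihydroxyphenyl)-4H-chromen-4-one | O=c1c(-c2c(O)cc(O)cc2O)c(-c2ccc(OCc3ccccc3)cc2)oc2cc(OCc3ccccc3)cc(OCc3ccccc3)c12
F5 | step 13 | 1-[4-(benzyloxy)phenyl]-3-chloropropan-1-one | O=C(CCCl)c1ccc(OCc2ccccc2)cc1
F6 | step 13 | (1R)-1-[4-(benzyloxy)phenyl]-3-chloropropan-1-ol | ClCC[C@@H](O)c1ccc(OCc2ccccc2)cc1
F7 | step 13 | 5,7-bis(benzyloxy)-2-[4-(benzyloxy)phenyl]-3-{4-[(1S)-1-[4-(benzyloxy)phenyl]-3-chloropropoxy]-2,6-dihydroxyphenyl}-4H-chromen-4-one | O=c1c(-c2c(O)cc(O[C@@H](CCCl)c3ccc(OCc4ccccc4)cc3)cc2O)c(-c2ccc(OCc3ccccc3)cc2)oc2cc(OCc3ccccc3)cc(OCc3ccccc3)c12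
F8 | step 12 | 5,7-bis(benzyloxy)-2-[4-(benzyloxy)phenyl]-3-(ethoxyethynyl)-4H-chromen-4-one | CCOC#Cc1c(-c2ccc(OCc3ccccc3)cc2)oc2cc(OCc3ccccc3)cc(OCc3ccccc3)c2c1=O
F9 | step 12 | 5,7-bis(benzyloxy)-2-[4-(benzyloxy)phenyl]-3-{(2S)-2-[4-(benzyloxy)phenyl]-5-ethoxy-7-hydroxy-3,4-dihydro-2H-chromen-6-yl}-4H-chromen-4-one | O=c1c(-c2c(O)cc3c(c2OCC)CC[C@@H](c2ccc(OCc4ccccc4)cc2)O3)c(-c2ccc(OCc3ccccc3)cc2)oc2cc(OCc3ccccc3)cc(OCc3ccccc3)c12
F10 | step 6 | 4,4-dichloro-2-{(3S)-3-[4-(benzyloxy)phenyl]-3-[(tert-butyldimethylsilyl)oxy]propyl}-3-ethoxycyclobut-2-en-1-one | CCOC1=C(CC[C@H](O[Si](C)(C)C(C)(C)C)c2ccc(OCc3ccccc3)cc2)C(=O)C1(Cl)Cl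
F0 | step 15 | none | none
A1 | alternative 1 | 5,7-bis(benzyloxy)-2-[4-(benzyloxy)phenyl]-3-[2,6-bis(benzyloxy)-4-{[(1S)-1-[4-(benzyloxy)phenyl]prop-2-en-1-yl]oxy}-3-ethenylphenyl]-4H-chromen-4-one | C=C[C@@H](c1ccc(OCc2ccccc2)cc1)Oc1cc(OCc2ccccc2)c(-c2c(-c3ccc(OCc4ccccc4)cc3)oc3cc(OCc4ccccc4)cc(OCc4ccccc4)c3c2=O)c(OCc2ccccc2)c1C=C
A2 | alternative 1 | 5,7-bis(benzyloxy)-2-[4-(benzyloxy)phenyl]-3-{(2S)-5,7-bis(benzyloxy)-2-[4-(benzyloxy)phenyl]-2H-chromen-6-yl}-4H-chromen-4-one | C1=C[C@@H](c2ccc(OCc3ccccc3)cc2)Oc2cc(OCc3ccccc3)c(-c3c(-c4ccc(OCc5ccccc5)cc4)oc4cc(OCc5ccccc5)cc(OCc5ccccc5)c4c3=O)c(OCc3ccccc3)c12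
A3 | alternative 2 | 2,4-bis(benzyloxy)-6-hydroxybenzaldehyde | O=Cc1c(O)cc(OCc2ccccc2)cc1OCc1ccccc1
A4 | alternative 2 | (2S)-5,7-bis(benzyloxy)-2-[4-(benzyloxy)phenyl]-6-{[4-(benzyloxy)phenyl]ethynyl}-3,4-dihydro-2H-chromene | C(#Cc1ccc(OCc2ccccc2)cc1)c3c(OCc4ccccc4)cc5c(c3OCc4ccccc4)CC[C@@H](c6ccc(OCc7ccccc7)cc6)O5
A5 | alternative 2 | 5,7-bis(benzyloxy)-2-[4-(benzyloxy)phenyl]-3-{(2S)-5,7-bis(benzyloxy)-2-[4-(benzyloxy)phenyl]-3,4-dihydro-2H-chromen-6-yl}-4H-chromen-4-one | O=c1c(-c2c(OCc4ccccc4)cc3c(c2OCc4ccccc4)CC[C@@H](c2ccc(OCc4ccccc4)cc2)O3)c(-c2ccc(OCc3ccccc3)cc2)oc2cc(OCc3ccccc3)cc(OCc3ccccc3)c12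
A6 | alternative 3 | 5,7-bis(benzyloxy)-2-[4-(benzyloxy)phenyl]-3-{4-[(1S)-1-[4-(benzyloxy)phenyl]-3-bromopropoxy]-2,6-dihydroxyphenyl}-4H-chromen-4-one | O=c1c(-c2c(O)cc(O[C@@H](CCBr)c3ccc(OCc4ccccc4)cc3)cc2O)c(-c2ccc(OCc3ccccc3)cc2)oc2cc(OCc3ccccc3)cc(OCc3ccccc3)c12
A7 | alternative 3 | 5,7-bis(benzyloxy)-2-[4-(benzyloxy)phenyl]-3-{(2S)-2-[4-(benzyloxy)phenyl]-5,7-dihydroxy-3,4-dihydro-2H-chromen-6-yl}-4H-chromen-4-one (identical with 25) | O=c1c(-c2c(O)cc3c(c2O)CC[C@@H](c2ccc(OCc4ccccc4)cc2)O3)c(-c2ccc(OCc3ccccc3)cc2)oc2cc(OCc3ccccc3)cc(OCc3ccccc3)c12
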